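The aldehyde is traced back to the methyl of an isopropenyl group (allylic C–H oxidation). Both acyl–O bonds are then cut, the (S)-carbinol on C5 goes back to an acetyl group carried as a dioxolane, and last the C2–C3 bond of the dihydrofuran ring is cut.
Enabling feature: in the dihydrofuran ring, C3 (benzylic, O-bearing) and C2 (bound to O1 and to a 1,1-disubstituted vinyl carbon) form a homoallylic alcohol. Both carbons hang on one benzene ring, C3 directly and C2 through O1. Cutting C2–C3 while joining the C3 oxygen to the vinyl CH2 terminus gives a cyclic benzyl allyl ether, an eight-membered 1,5-benzodioxocine with a (Z)-aryl enol ether.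
Forward: the benzene ring is bought. Two Williamson etherifications of a salicyl alcohol with methallyl dichloride close the eight-membered ring, and the alkene is moved next to O1. A transannular [2,3]-Wittig shift then contracts the ring to the dihydrofuran.
Stereochemistry: the cis C2/C3 relationship comes from the cis-fused bicyclic transition state, and the absolute sense from t-BuLi with a chiral bis(oxazoline). The side-chain (S) centre comes from an (S,S)-TsDPEN ruthenium transfer hydrogenation, which also turns leftover antipode into a separable diastereomer.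
End game: isovalerate on C3, ketal removal, ketone reduction, senecioate, then oxidation of the isopropenyl methyl to the enal as the last step.
Key step: step 6

Assumption: the sense of induction of the bis(oxazoline) ligand on this new ring system cannot be derived from open-chain cases. Both antipodes of the ligand are available from valinol, and whichever delivers the drawn enantiomer, as established by a first run, would be used.

Step 1
Reactants: 1 methyl 5-acetyl-2-hydroxybenzoate; 2 ethylene glycol
Product: 3 methyl 2-hydroxy-5-(2-methyl-1,3-dioxolan-2-yl)benzoate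
Conditions: ethylene glycol (5 equiv), p-TsOH·H2O (cat.), toluene, Dean–Stark, reflux; Et3N quench
Reagents that add atoms: ethylene glycol (2), OCCO
Why: Acid-catalysed ketalisation with azeotropic water removal masks the only ketone against the hydride and organolithium steps to come, and partial transesterification of the salicylate by the diol would be harmless because step 2 reduces any such ester to the same alcohol.

Step 2
Reactants: 3 methyl 2-hydroxy-5-(2-methyl-1,3-dioxolan-2-yl)benzoate
Product: 4 2-(hydroxymethyl)-4-(2-methyl-1,3-dioxolan-2-yl)phenol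
Conditions: LiAlH4, THF, 0 °C → rt; H2O/aq NaOH work-up
Reagents that add atoms: none
Why: LiAlH4 reduction of an aryl ester stops at the benzylic alcohol, the phenoxide formed first is inert, and the basic work-up keeps the acid-labile dioxolane in place.

Step 3
Reactants: 4 2-(hydroxymethyl)-4-(2-methyl-1,3-dioxolan-2-yl)phenol; 5 3-chloro-2-(chloromethyl)prop-1-ene
Product: 6 [2-{[2-(chloromethyl)prop-2-en-1-yl]oxy}-5-(2-methyl-1,3-dioxolan-2-yl)phenyl]methanol
Conditions: K2CO3, 5 (3 equiv), DMF, rt → 40 °C
Reagents that add atoms: 3-chloro-2-(chloromethyl)prop-1-ene (5), C=C(CCl)CCl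
Why: Williamson etherification under carbonate conditions ionises only the phenol, so the benzylic alcohol stays free, and the excess of the volatile bis-electrophile suppresses double aryloxylation.

Step 4
Reactants: 6 [2-{[2-(chloromethyl)prop-2-en-1-yl]oxy}-5-(2-methyl-1,3-dioxolan-2-yl)phenyl]methanol
Product: 7 3-methylidene-8-(2-methyl-1,3-dioxolan-2-yl)-3,4-dihydro-2H,6H-1,5-benzodioxocine
Conditions: NaH (1.5 equiv), n-Bu4NI (0.1 equiv), THF, slow addition (about 0.005 M), reflux
Reagents that add atoms: none
Why: Intramolecular Williamson etherification of the alkoxide on the allylic chloride, sped up by in situ halide exchange and run under high dilution, should close the eight-membered ring because the arene, the sp2 carbon and the two ring oxygens remove most of the torsional and transannular strain that normally slows medium-ring closure.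

Step 5
Reactants: 7 3-methylidene-8-(2-methyl-1,3-dioxolan-2-yl)-3,4-dihydro-2H,6H-1,5-benzodioxocine
Product: 8 (2Z)-3-methyl-8-(2-methyl-1,3-dioxolan-2-yl)-4H,6H-1,5-benzodioxocine
Conditions: KOtBu (0.3 equiv), DMSO, rt
Reagents that add atoms: none
Why: Base-mediated allyl-to-propenyl ether isomerisation runs through the most acidic allylic position, which is the ArO–CH2 group since aryl allyl ethers isomerise much faster than alkyl allyl ethers, and the eight-membered ring admits only the ring-cis, hence (Z), trisubstituted enol ether.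

Step 6
Reactants: 8 (2Z)-3-methyl-8-(2-methyl-1,3-dioxolan-2-yl)-4H,6H-1,5-benzodioxocine
Product: 11 (2R,3R)-5-(2-methyl-1,3-dioxolan-2-yl)-2-(prop-1-en-2-yl)-2,3-dihydro-1-benzofuran-3-ol, via C6-lithiated benzodioxocine 9 (not isolated), via lithium C3-alkoxide 10 (not isolated)
Conditions: t-BuLi (1.5 equiv), C2-symmetric 2,2'-(pentane-3,3-diyl)bis(4-isopropyl-4,5-dihydro-1,3-oxazole) (1.6 equiv, the enantiomer that gives the (2R,3R)-alcohol), Et2O/pentane, −78 → −40 °C; then H2O
Reagents that add atoms: none
Why: Proposed new method: the t-BuLi–bis(oxazoline) complex removes one of the two enantiotopic hydrogens at benzylic C6 of 8, and the α-oxybenzyllithium 9 bonds through C6 to the aryloxy-bearing alkene carbon C2 across the ring while the allylic C4–O5 bond breaks in a concerted, suprafacial five-centre [2,3]-Wittig shift, so that C6 becomes C3 of 11, C4 becomes the =CH2 of the isopropenyl group and O5 becomes the C3 alkoxide 10, the driving force being the change from carbanion to alkoxide plus the loss of medium-ring strain. The closest known reaction types are the transannular [2,3]-Wittig ring contractions of large-ring diallyl and allyl propargyl ethers, the ligand-controlled enantioselective [2,3]-Wittig shift of open-chain benzyl allyl ethers and the t-BuLi/bis(oxazoline) lithiation of cyclic benzyl ethers such as isochroman, whereas an eight-to-five contraction and an enol ether as the accepting terminus are without precedent. The dihydrofuran ring closes in the 5-exo-trig mode on the C2=C3 enol ether bond (C3 of 8 stays outside the new ring), a benzylic-carbon-to-O-bound-carbon closure of the kind that also works in intramolecular Wittig benzofuran syntheses, and it is helped by the larger LUMO coefficient of an enol ether at its oxygen-bearing carbon. The relative configuration is set by the ring, because the five-centre array and the nascent dihydrofuran share the forming bond and can only be cis-fused (bicyclo[3.3.0] geometry), so O5 on the new C3 and the isopropenyl carbon on C2, still linked through C4, must come out cis. The absolute configuration at C3 is set by the chiral ligand, which should select the pro-R hydrogen, followed by the inversion at the lithiated carbon that is typical of α-oxyorganolithiums, and C2 then follows from the cis constraint because only one alkene face can reach the carbanion. The step needs benzylic instead of allylic, vinylic or ring lithiation and a [2,3] instead of a [1,2] shift: C6–H is the only C–H activated by both an aryl group and an oxygen and lies between the lithium-binding O5 and O1, an anion at C4 would place charge on the donor-substituted C2, the vinylic hydrogen sits in a hindered trisubstituted enol ether, and the low temperature with the reacting termini held face to face disfavours the homolytic [1,2] route.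

Step 7
Reactants: 11 (2R,3R)-5-(2-methyl-1,3-dioxolan-2-yl)-2-(prop-1-en-2-yl)-2,3-dihydro-1-benzofuran-3-ol; 12 3-methylbutanoic anhydride (isovaleric anhydride)
Product: 13 (2R,3R)-5-(2-methyl-1,3-dioxolan-2-yl)-2-(prop-1-en-2-yl)-2,3-dihydro-1-benzofuran-3-yl 3-methylbutanoate
Conditions: 12 (1.5 equiv), Et3N, 4-(dimethylamino)pyridine (DMAP, cat.), CH2Cl2, 0 °C → rt
Reagents that add atoms: 3-methylbutanoic anhydride (12), CC(C)CC(=O)OC(=O)CC(C)C
Why: DMAP-catalysed acyl transfer from the anhydride to the secondary benzylic hydroxyl leaves the C3–O bond untouched, so C2 and C3 keep their configuration, and the weakly basic, acid-free medium spares the dioxolane and avoids elimination to the benzofuran.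

Step 8
Reactants: 13 (2R,3R)-5-(2-methyl-1,3-dioxolan-2-yl)-2-(prop-1-en-2-yl)-2,3-dihydro-1-benzofuran-3-yl 3-methylbutanoate
Product: 14 (2R,3R)-5-acetyl-2-(prop-1-en-2-yl)-2,3-dihydro-1-benzofuran-3-yl 3-methylbutanoate
Conditions: pyridinium p-toluenesulfonate (cat.), acetone/H2O, rt
Reagents that add atoms: water, O
Why: Acid-catalysed ketal hydrolysis is especially fast here because the oxocarbenium ion is stabilised by the para ring oxygen O1, so a buffered acid at room temperature should suffice and leave the ionisable C3 ester and the isopropenyl group alone.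

Step 9
Reactants: 14 (2R,3R)-5-acetyl-2-(prop-1-en-2-yl)-2,3-dihydro-1-benzofuran-3-yl 3-methylbutanoate
Product: 15 (2R,3R)-5-[(1S)-1-hydroxyethyl]-2-(prop-1-en-2-yl)-2,3-dihydro-1-benzofuran-3-yl 3-methylbutanoate
Conditions: RuCl[(S,S)-TsDPEN](p-cymene) (1 mol %), HCO2H–Et3N (5:2), CH2Cl2, rt
Reagents that add atoms: none
Why: Noyori–Ikariya asymmetric transfer hydrogenation with the (S,S)-TsDPEN ruthenium catalyst delivers hydride to the Re face of aryl methyl ketones and thus sets the (S)-carbinol under pure catalyst control without touching alkene or ester, and since this centre is set independently any (2S,3S) material left from step 6 becomes a diastereomer that can be removed here by chromatography or crystallisation.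

Step 10
Reactants: 15 (2R,3R)-5-[(1S)-1-hydroxyethyl]-2-(prop-1-en-2-yl)-2,3-dihydro-1-benzofuran-3-yl 3-methylbutanoate; 16 3-methylbut-2-enoic acid (senecioic acid)
Product: 17 (1S)-1-[(2R,3R)-3-(3-methylbutanoyloxy)-2-(prop-1-en-2-yl)-2,3-dihydro-1-benzofuran-5-yl]ethyl 3-methylbut-2-enoate
Conditions: 16, N,N'-dicyclohexylcarbodiimide (DCC), DMAP (cat.), CH2Cl2, 0 °C → rt
Reagents that add atoms: 3-methylbut-2-enoic acid (16), CC(C)=CC(=O)O
Why: Steglich esterification acylates the oxygen and never breaks the C–O bond of the easily ionised para-alkoxybenzylic carbinol, so the (S) centre is retained, and carbodiimide activation avoids the vinylketene pathway by which senecioyl chloride and amine bases give deconjugated esters.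

Step 11
Reactants: 17 (1S)-1-[(2R,3R)-3-(3-methylbutanoyloxy)-2-(prop-1-en-2-yl)-2,3-dihydro-1-benzofuran-5-yl]ethyl 3-methylbut-2-enoate
Product: 19 (1S)-1-[(2R,3R)-3-(3-methylbutanoyloxy)-2-(3-oxoprop-1-en-2-yl)-2,3-dihydro-1-benzofuran-5-yl]ethyl 3-methylbut-2-enoate (CNP0325942.1), via allylic alcohol 18 (not isolated)
Conditions: SeO2 (0.3 equiv), t-BuOOH (decane solution), CH2Cl2, 0 °C → rt; filtration, then activated MnO2, CH2Cl2, rt
Reagents that add atoms: tert-butyl hydroperoxide, CC(C)(C)OO (terminal oxygen source); selenium dioxide, O=[Se]=O (oxygen carrier)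
Why: Riley allylic oxidation (ene reaction at the terminal =CH2 followed by [2,3]-sigmatropic shift of the allylseleninic acid) should pick the only electron-rich alkene, attack its methyl group because the C2–H bond lies near the alkene plane and is inductively deactivated by O1 and the neighbouring ester, and leave the electron-poor senecioate alone, while MnO2 carries allylic alcohol 18 on to the enal under neutral conditions that do not disturb the three stereocentres.

Compound list
1 | methyl 5-acetyl-2-hydroxybenzoate | COC(=O)c1cc(C(C)=O)ccc1O | starting material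
2 | ethylene glycol | OCCO | starting material
3 | methyl 2-hydroxy-5-(2-methyl-1,3-dioxolan-2-yl)benzoate | COC(=O)c1cc(C2(C)OCCO2)ccc1O | intermediate
4 | 2-(hydroxymethyl)-4-(2-methyl-1,3-dioxolan-2-yl)phenol | OCc1cc(C2(C)OCCO2)ccc1O | intermediate
5 | 3-chloro-2-(chloromethyl)prop-1-ene | C=C(CCl)CCl | starting material
6 | [2-{[2-(chloromethyl)prop-2-en-1-yl]oxy}-5-(2-methyl-1,3-dioxolan-2-yl)phenyl]methanol | C=C(CCl)COc1ccc(C2(C)OCCO2)cc1CO | intermediate
7 | 3-methylidene-8-(2-methyl-1,3-dioxolan-2-yl)-3,4-dihydro-2H,6H-1,5-benzodioxocine | C=C1COCc2cc(C3(C)OCCO3)ccc2OC1 | intermediate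
8 | (2Z)-3-methyl-8-(2-methyl-1,3-dioxolan-2-yl)-4H,6H-1,5-benzodioxocine | C/C1=C/Oc2ccc(C3(C)OCCO3)cc2COC1 | intermediate
9 | (2Z,6R)-6-lithio-3-methyl-8-(2-methyl-1,3-dioxolan-2-yl)-4H,6H-1,5-benzodioxocine (drawn for the invertive course; not isolated) | C/C1=C/Oc2ccc(C3(C)OCCO3)cc2[C@@H]([Li])OC1 | intermediate
10 | lithium (2R,3R)-5-(2-methyl-1,3-dioxolan-2-yl)-2-(prop-1-en-2-yl)-2,3-dihydro-1-benzofuran-3-olate (not isolated) | C=C(C)[C@H]1Oc2ccc(C3(C)OCCO3)cc2[C@H]1O[Li] | intermediate
11 | (2R,3R)-5-(2-methyl-1,3-dioxolan-2-yl)-2-(prop-1-en-2-yl)-2,3-dihydro-1-benzofuran-3-ol (cis) | C=C(C)[C@H]1Oc2ccc(C3(C)OCCO3)cc2[C@H]1O | intermediate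
12 | 3-methylbutanoic anhydride | CC(C)CC(=O)OC(=O)CC(C)C | starting material
13 | (2R,3R)-5-(2-methyl-1,3-dioxolan-2-yl)-2-(prop-1-en-2-yl)-2,3-dihydro-1-benzofuran-3-yl 3-methylbutanoate | C=C(C)[C@H]1Oc2ccc(C3(C)OCCO3)cc2[C@H]1OC(=O)CC(C)C | intermediate
14 | (2R,3R)-5-acetyl-2-(prop-1-en-2-yl)-2,3-dihydro-1-benzofuran-3-yl 3-methylbutanoate | C=C(C)[C@H]1Oc2ccc(C(C)=O)cc2[C@H]1OC(=O)CC(C)C | intermediate
15 | (2R,3R)-5-[(1S)-1-hydroxyethyl]-2-(prop-1-en-2-yl)-2,3-dihydro-1-benzofuran-3-yl 3-methylbutanoate | C=C(C)[C@H]1Oc2ccc([C@H](C)O)cc2[C@H]1OC(=O)CC(C)C | intermediate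
16 | 3-methylbut-2-enoic acid | CC(C)=CC(=O)O | starting material
17 | (1S)-1-[(2R,3R)-3-(3-methylbutanoyloxy)-2-(prop-1-en-2-yl)-2,3-dihydro-1-benzofuran-5-yl]ethyl 3-methylbut-2-enoate | C=C(C)[C@H]1Oc2ccc([C@H](C)OC(=O)C=C(C)C)cc2[C@H]1OC(=O)CC(C)C | intermediate
18 | (1S)-1-[(2R,3R)-2-(3-hydroxyprop-1-en-2-yl)-3-(3-methylbutanoyloxy)-2,3-dihydro-1-benzofuran-5-yl]ethyl 3-methylbut-2-enoate (not isolated) | C=C(CO)[C@H]1Oc2ccc([C@H](C)OC(=O)C=C(C)C)cc2[C@H]1OC(=O)CC(C)C | intermediate
19 | (1S)-1-[(2R,3R)-3-(3-methylbutanoyloxy)-2-(3-oxoprop-1-en-2-yl)-2,3-dihydro-1-benzofuran-5-yl]ethyl 3-methylbut-2-enoate | C=C(C=O)[C@H]1Oc2ccc([C@H](C)OC(=O)C=C(C)C)cc2[C@H]1OC(=O)CC(C)C | target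

Total step count: 11. Longest linear sequence: 11 steps (1 → 19).

Steps most likely to fail

Step 6. Several things may go wrong.
- Lithiation may stray to the allylic, vinylic or aromatic positions.
- The ring-bound benzylic anion may be poorly aligned for the transannular attack, so that the homolytic [1,2] shift takes over.
- The ligand may discriminate only weakly between the two benzylic hydrogens.

The fallback gives up the sigmatropic step and uses known chemistry only. It sets out from 3 and comes back at 13. O-Alkylation of 3 with methyl bromoacetate (K2CO3, acetone) should give methyl 2-(2-methoxy-2-oxoethoxy)-5-(2-methyl-1,3-dioxolan-2-yl)benzoate F1. Dieckmann condensation of this diester (NaOMe, toluene/MeOH) forms the C2–C3 bond and gives methyl 3-hydroxy-5-(2-methyl-1,3-dioxolan-2-yl)-1-benzofuran-2-carboxylate F2, the enol of the 3-oxo ester. The next reaction is asymmetric transfer hydrogenation with dynamic kinetic resolution (RuCl[(S,S)-TsDPEN](p-cymene), HCO2Na, H2O/CH2Cl2). This reaction type is established for 2-substituted benzofuran-3(2H)-ones and for cyclic and α-alkoxy β-keto esters. It should reduce the rapidly epimerising keto tautomer from the face opposite the ester and give the cis product methyl (2S,3R)-3-hydroxy-5-(2-methyl-1,3-dioxolan-2-yl)-2,3-dihydro-1-benzofuran-2-carboxylate F3. The S descriptor at C2 reflects only a change of CIP priorities. Excess MeMgBr (THF, −78 → 0 °C) should then give (2S,3R)-2-(2-hydroxypropan-2-yl)-5-(2-methyl-1,3-dioxolan-2-yl)-2,3-dihydro-1-benzofuran-3-ol F4. Acylation with 12 (Et3N, DMAP) should occur only at the secondary hydroxyl and give (2S,3R)-2-(2-hydroxypropan-2-yl)-5-(2-methyl-1,3-dioxolan-2-yl)-2,3-dihydro-1-benzofuran-3-yl 3-methylbutanoate F5. Dehydration of the tertiary alcohol toward a methyl group with methyl N-(triethylammoniosulfonyl)carbamate (Burgess reagent, toluene, 50 °C) leads to 13.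

Step 5. The double bond may migrate toward O5 instead of O1, or the two enol ethers may equilibrate. The ring closure before it may also lose material to oligomerisation. The fallback places the enol ether by a stereoretentive C–O coupling instead of an isomerisation. It sets out from 3 and comes back at 8. (Z)-3-Iodo-2-methylprop-2-en-1-ol F6 is made from propargyl alcohol by CuI-catalysed methylmagnesiation (MeMgBr) and quenching with I2. Ullmann-type O-vinylation of 3 with this iodide (CuI, N,N-dimethylglycine, Cs2CO3, dioxane, 90 °C) should give methyl 2-{[(1Z)-3-hydroxy-2-methylprop-1-en-1-yl]oxy}-5-(2-methyl-1,3-dioxolan-2-yl)benzoate F7 with retention of alkene geometry. Any lactonisation at this stage would be harmless. LiAlH4 (THF, 0 °C) then gives the diol (2Z)-3-[2-(hydroxymethyl)-4-(2-methyl-1,3-dioxolan-2-yl)phenoxy]-2-methylprop-2-en-1-ol F8. Treatment with NaH (2.2 equiv) and TsCl (1 equiv) in dilute THF forms a monosulfonate in the flask. It is drawn as [2-{[(1Z)-3-hydroxy-2-methylprop-1-en-1-yl]oxy}-5-(2-methyl-1,3-dioxolan-2-yl)phenyl]methyl 4-methylbenzenesulfonate F9, and sulfonylation at the other hydroxyl would lead to the same ring. Displacement by the remaining alkoxide closes the ring to 8.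

Step 11. The ene reaction may abstract the C2 methine hydrogen instead of a methyl hydrogen. The senecioate methyl groups may be oxidised in competition. The selenous acid medium may also cause loss of the C3 ester with aromatisation. The fallback replaces C–H oxygenation by chlorination and N-oxide oxidation. It sets out from 17 and comes back at 19. Ene-type allylic chlorination (N-chlorosuccinimide, PhSeCl cat., CH2Cl2, rt) should give (1S)-1-[(2R,3R)-2-(3-chloroprop-1-en-2-yl)-3-(3-methylbutanoyloxy)-2,3-dihydro-1-benzofuran-5-yl]ethyl 3-methylbut-2-enoate F10. A Kornblum-type oxidation with N-methylmorpholine N-oxide (NaI cat., MeCN, rt → 40 °C) then converts it into 19.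

Further compounds
F1 | step 6 | methyl 2-(2-methoxy-2-oxoethoxy)-5-(2-methyl-1,3-dioxolan-2-yl)benzoate | COC(=O)COc1ccc(C2(C)OCCO2)cc1C(=O)OC
F2 | step 6 | methyl 3-hydroxy-5-(2-methyl-1,3-dioxolan-2-yl)-1-benzofuran-2-carboxylate | COC(=O)c1oc2ccc(C3(C)OCCO3)cc2c1O
F3 | step 6 | methyl (2S,3R)-3-hydroxy-5-(2-methyl-1,3-dioxolan-2-yl)-2,3-dihydro-1-benzofuran-2-carboxylate | COC(=O)[C@H]1Oc2ccc(C3(C)OCCO3)cc2[C@H]1O
F4 | step 6 | (2S,3R)-2-(2-hydroxypropan-2-yl)-5-(2-methyl-1,3-dioxolan-2-yl)-2,3-dihydro-1-benzofuran-3-ol | CC(C)(O)[C@H]1Oc2ccc(C3(C)OCCO3)cc2[C@H]1O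
F5 | step 6 | (2S,3R)-2-(2-hydroxypropan-2-yl)-5-(2-methyl-1,3-dioxolan-2-yl)-2,3-dihydro-1-benzofuran-3-yl 3-methylbutanoate | CC(C)(O)[C@H]1Oc2ccc(C3(C)OCCO3)cc2[C@H]1OC(=O)CC(C)C
F6 | step 5 | (Z)-3-iodo-2-methylprop-2-en-1-ol | I/C=C(/C)CO
F7 | step 5 | methyl 2-{[(1Z)-3-hydroxy-2-methylprop-1-en-1-yl]oxy}-5-(2-methyl-1,3-dioxolan-2-yl)benzoate | COC(=O)c1cc(C2(C)OCCO2)ccc1O/C=C(/C)CO
F8 | step 5 | (2Z)-3-[2-(hydroxymethyl)-4-(2-methyl-1,3-dioxolan-2-yl)phenoxy]-2-methylprop-2-en-1-ol | OCc1cc(C2(C)OCCO2)ccc1O/C=C(/C)CO
F9 | step 5 | [2-{[(1Z)-3-hydroxy-2-methylprop-1-en-1-yl]oxy}-5-(2-methyl-1,3-dioxolan-2-yl)phenyl]methyl 4-methylbenzenesulfonate | Cc1ccc(cc1)S(=O)(=O)OCc1cc(C2(C)OCCO2)ccc1O/C=C(/C)CO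
F10 | step 11 | (1S)-1-[(2R,3R)-2-(3-chloroprop-1-en-2-yl)-3-(3-methylbutanoyloxy)-2,3-dihydro-1-benzofuran-5-yl]ethyl 3-methylbut-2-enoate | C=C(CCl)[C@H]1Oc2ccc([C@H](C)OC(=O)C=C(C)C)cc2[C@H]1OC(=O)CC(C)C
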